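The two 2,3-cis pyranone rings C share the C3–C3'' bond, so C2, C3, C3'', C2'' with C4 and C4'' form a C2-symmetric succinyl core with a β-oxygen on each arm. The core is made as an all-R double syn-aldol, stored as its bislactone and opened in two stages to a bis(morpholine amide) with one free and one silylated carbinol. The key step exploits the 1,3-relationship of O1 and C4 in ring C: two different 3,5-dialkoxybenzynes are inserted, one after the other in one flask, between each carbinol oxygen and its own amide carbonyl, which joins O1 to C8a and C4 to C4a of ring A at once and touches no stereocentre.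

Key step: step 11

Remark: the target is read as the (2R,3R,2''R,3''R) isomer, 2,3-cis in both chromanone rings; doubly primed locants belong to the 5-hydroxy-7-methoxy unit, ring A is the benzo ring and ring C the pyranone ring.

Step 1
Reactants: 1 3,5-dimethoxyphenol
Product: 2 2-bromo-3,5-dimethoxyphenol
Conditions: NBS (1.0 equiv), CH2Cl2, −78 → 0 °C
Reagents that add atoms: N-bromosuccinimide, O=C1CCC(=O)N1Br
Why: Electrophilic aromatic bromination ortho to the free hydroxyl, at the site between OH and OMe that is less hindered than the one between the two methoxy groups.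

Step 2
Reactants: 2 2-bromo-3,5-dimethoxyphenol
Product: 5 3,5-dimethoxy-2-(trimethylsilyl)phenyl trifluoromethanesulfonate, via aryl trimethylsilyl ether 3 (not isolated), via lithium silylphenoxide 4 (not isolated)
Conditions: HMDS, THF, 70 °C, evaporate; n-BuLi, THF, −100 °C; Tf2O, −100 → 23 °C
Reagents that add atoms: hexamethyldisilazane, C[Si](C)(C)N[Si](C)(C)C; triflic anhydride, O=S(=O)(OS(=O)(=O)C(F)(F)F)C(F)(F)F
Why: O-silylation, bromine–lithium exchange with retro-Brook 1,3-shift of silicon from oxygen to carbon, then O-triflation of the phenoxide, the usual one-flask route to 2-silylaryl triflates.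

Step 3
Reactants: 6 3,5-bis(benzyloxy)phenol
Product: 7 3,5-bis(benzyloxy)-2-bromophenol
Conditions: NBS (1.0 equiv), CH2Cl2, −78 → 0 °C
Reagents that add atoms: N-bromosuccinimide, O=C1CCC(=O)N1Br
Why: Electrophilic aromatic bromination ortho to the free hydroxyl, as in step 1.

Step 4
Reactants: 7 3,5-bis(benzyloxy)-2-bromophenol
Product: 10 3,5-bis(benzyloxy)-2-(trimethylsilyl)phenyl trifluoromethanesulfonate, via aryl trimethylsilyl ether 8 (not isolated), via lithium silylphenoxide 9 (not isolated)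
Conditions: HMDS, THF, 70 °C, evaporate; n-BuLi, THF, −100 °C; Tf2O, −100 → 23 °C
Reagents that add atoms: hexamethyldisilazane, C[Si](C)(C)N[Si](C)(C)C; triflic anhydride, O=S(=O)(OS(=O)(=O)C(F)(F)F)C(F)(F)F
Why: O-silylation, bromine–lithium exchange with retro-Brook shift and O-triflation as in step 2; the exchange at −100 °C should outrun benzylic deprotonation of the benzyl ethers.

Step 5
Reactants: 11 (R)-4-benzyl-1,3-oxazolidin-2-one; 12 succinyl chloride
Product: 13 1,4-bis[(4R)-4-benzyl-2-oxo-1,3-oxazolidin-3-yl]butane-1,4-dione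
Conditions: 11 (2.05 equiv), n-BuLi, THF, −78 °C; 12 (1.0 equiv), −78 → 0 °C
Reagents that add atoms: none
Why: N-acylation of the lithiated oxazolidinone by both ends of the diacid chloride.

Step 6
Reactants: 13 1,4-bis[(4R)-4-benzyl-2-oxo-1,3-oxazolidin-3-yl]butane-1,4-dione; 14 4-methoxybenzaldehyde
Product: 15 (2R,3R)-1,4-bis[(4R)-4-benzyl-2-oxo-1,3-oxazolidin-3-yl]-2,3-bis[(R)-hydroxy(4-methoxyphenyl)methyl]butane-1,4-dione
Conditions: Bu2BOTf (2.4 equiv), i-Pr2NEt (2.8 equiv), CH2Cl2, 0 °C; 14 (2.6 equiv), −78 → 0 °C; H2O2, aq. NaH2PO4/Na2HPO4 (pH 7), MeOH, 0 °C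
Reagents that add atoms: none
Why: Twofold Evans syn aldol, in which each (Z)-boron enolate reacts through a Zimmerman–Traxler chair on the face left open by its own (R)-4-benzyl auxiliary, so that both α-carbons (later C3, C3'') and both carbinol carbons (later C2, C2'') should come out R with the syn relationship that becomes 2,3-cis.

Step 7
Reactants: 15 (2R,3R)-1,4-bis[(4R)-4-benzyl-2-oxo-1,3-oxazolidin-3-yl]-2,3-bis[(R)-hydroxy(4-methoxyphenyl)methyl]butane-1,4-dione
Product: 16 (3R,3aR,6R,6aR)-3,6-bis(4-methoxyphenyl)tetrahydro-1H,3H-furo[3,4-c]furan-1,4-dione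
Conditions: DMAP (0.2 equiv), i-Pr2NEt, toluene, 60 °C
Reagents that add atoms: none
Why: Twofold lactonisation by acyl transfer, each carbinol oxygen attacking the γ-imide carbonyl (5-exo-trig) and expelling the oxazolidinone, which should give the cis-fused bislactone with both aryl groups exo without touching a stereocentre.

Step 8
Reactants: 16 (3R,3aR,6R,6aR)-3,6-bis(4-methoxyphenyl)tetrahydro-1H,3H-furo[3,4-c]furan-1,4-dione
Product: 17 (3R,4R,5R)-3-[(R)-hydroxy(4-methoxyphenyl)methyl]-5-(4-methoxyphenyl)-4-(morpholine-4-carbonyl)oxolan-2-one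
Conditions: Me3Al (1.05 equiv), morpholine (1.05 equiv), CH2Cl2, 0 °C; then 16, −20 → 0 °C; aq. potassium sodium tartrate
Reagents that add atoms: morpholine, C1COCCN1
Why: Aluminium amide aminolysis of one lactone; the two lactones are equivalent by C2 symmetry and the strained bicyclic bislactone should open faster than the monocyclic lactone that remains.

Step 9
Reactants: 17 (3R,4R,5R)-3-[(R)-hydroxy(4-methoxyphenyl)methyl]-5-(4-methoxyphenyl)-4-(morpholine-4-carbonyl)oxolan-2-one
Product: 18 (3R,4R,5R)-3-[(R)-[(tert-butyldimethylsilyl)oxy](4-methoxyphenyl)methyl]-5-(4-methoxyphenyl)-4-(morpholine-4-carbonyl)oxolan-2-one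
Conditions: TBSOTf (1.3 equiv), 2,6-lutidine, CH2Cl2, −78 → 0 °C
Reagents that add atoms: tert-butyldimethylsilyl triflate, CC(C)(C)[Si](C)(C)OS(=O)(=O)C(F)(F)F
Why: Silylation of the secondary alcohol, which also stops it from closing back onto the γ-amide.

Step 10
Reactants: 18 (3R,4R,5R)-3-[(R)-[(tert-butyldimethylsilyl)oxy](4-methoxyphenyl)methyl]-5-(4-methoxyphenyl)-4-(morpholine-4-carbonyl)oxolan-2-one
Product: 19 (2R,3R)-2-[(R)-[(tert-butyldimethylsilyl)oxy](4-methoxyphenyl)methyl]-3-[(R)-hydroxy(4-methoxyphenyl)methyl]-1,4-di(morpholin-4-yl)butane-1,4-dione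
Conditions: Me3Al (3 equiv), morpholine (3 equiv), CH2Cl2, 0 → 40 °C; aq. potassium sodium tartrate; silica buffered with Et3N
Reagents that add atoms: morpholine, C1COCCN1
Why: Aluminium amide aminolysis of the remaining γ-lactone frees the second carbinol and forms the second tertiary amide, leaving the silyl ether and all four stereocentres unchanged.

Step 11
Reactants: 19 (2R,3R)-2-[(R)-[(tert-butyldimethylsilyl)oxy](4-methoxyphenyl)methyl]-3-[(R)-hydroxy(4-methoxyphenyl)methyl]-1,4-di(morpholin-4-yl)butane-1,4-dione; 5 3,5-dimethoxy-2-(trimethylsilyl)phenyl trifluoromethanesulfonate; 10 3,5-bis(benzyloxy)-2-(trimethylsilyl)phenyl trifluoromethanesulfonate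
Product: 24 (2R,3R)-5,7-bis(benzyloxy)-3-[(2R,3R)-5,7-dimethoxy-2-(4-methoxyphenyl)-4-oxochroman-3-yl]-2-(4-methoxyphenyl)chroman-4-one, via 3,5-dimethoxybenzyne 20 (not isolated), via mono-hemiaminal alkoxide 21 (not isolated), via 3,5-bis(benzyloxy)benzyne 22 (not isolated), via bis-hemiaminal dialkoxide 23 (not isolated)
Conditions: NaH (1.05 equiv), THF, 0 °C; 5 (1.1 equiv), Bu4N[Ph3SiF2] (TBAT, 1.3 equiv), 0 → 23 °C; then (Me2N)3S[Me3SiF2] (TASF, 4 equiv), 23 °C, slow addition of 10 (1.5 equiv); sat. aq. NH4Cl, 0 °C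
Reagents that add atoms: none
Why: Proposed new method: an alkoxide adds to a 3,5-dialkoxybenzyne at the aryne carbon remote from the 3-alkoxy group, and the aryl anion so formed, ortho to that alkoxy group, attacks the morpholine amide β to the oxygen, so O1–C8a and C4–C4a form in one insertion; the closest known reaction type is the aryne annulation of salicylate esters to xanthones, extended here to an aliphatic β-alkoxy amide. Each ring C closes by 6-exo-trig attack of the aryl anion on the amide carbonyl. No stereocentre is made or touched, because the C2–O and C3–C4 bonds stay intact and the tetrahedral morpholine hemiaminal alkoxides 21 and 23 should not collapse before the buffered quench, so neither cis-configured C3 sits next to a free ketone under basic conditions. The step needs regioselectivity on the aryne, secured by the inductive polarisation from the 3-alkoxy group that places the carbonyl next to the 5-oxygen, and site selectivity between the two carbinol oxygens, secured by timing: the free hydroxyl is deprotonated and consumed first, while the TBS ether should survive the difluorotriphenylsilicate and is unmasked by TASF only after 5 is used up. Tertiary amides are chosen because they resist the γ-alkoxide, which an ester or imide would not.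

Step 12
Reactants: 24 (2R,3R)-5,7-bis(benzyloxy)-3-[(2R,3R)-5,7-dimethoxy-2-(4-methoxyphenyl)-4-oxochroman-3-yl]-2-(4-methoxyphenyl)chroman-4-one
Product: 25 (2R,3R)-5,7-dihydroxy-3-[(2R,3R)-5-hydroxy-7-methoxy-2-(4-methoxyphenyl)-4-oxochroman-3-yl]-2-(4-methoxyphenyl)chroman-4-one
Conditions: BCl3 (8 equiv), pentamethylbenzene (6 equiv), CH2Cl2, −78 → 0 °C; MeOH
Reagents that add atoms: none
Why: Lewis-acid ether cleavage, in which BCl3 with a cation scavenger removes the two benzyl groups at low temperature and, by chelation to the C4'' carbonyl, only the peri 5''-methyl ether on warming, so the three non-chelated methyl ethers should survive.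

Compound list
1 | 3,5-dimethoxyphenol | COc1cc(O)cc(OC)c1 | starting material
2 | 2-bromo-3,5-dimethoxyphenol | COc1cc(O)c(Br)c(OC)c1 | intermediate
3 | (2-bromo-3,5-dimethoxyphenoxy)trimethylsilane | COc1cc(O[Si](C)(C)C)c(Br)c(OC)c1 | intermediate
4 | lithium 3,5-dimethoxy-2-(trimethylsilyl)phenoxide | [Li+].COc1cc([O-])c([Si](C)(C)C)c(OC)c1 | intermediate
5 | 3,5-dimethoxy-2-(trimethylsilyl)phenyl trifluoromethanesulfonate | COc1cc(OC)c([Si](C)(C)C)c(OS(=O)(=O)C(F)(F)F)c1 | intermediate
6 | 3,5-bis(benzyloxy)phenol | Oc1cc(OCc2ccccc2)cc(OCc2ccccc2)c1 | starting material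
7 | 3,5-bis(benzyloxy)-2-bromophenol | Oc1cc(OCc2ccccc2)cc(OCc2ccccc2)c1Br | intermediate
8 | [3,5-bis(benzyloxy)-2-bromophenoxy]trimethylsilane | C[Si](C)(C)Oc1cc(OCc2ccccc2)cc(OCc2ccccc2)c1Br | intermediate
9 | lithium 3,5-bis(benzyloxy)-2-(trimethylsilyl)phenoxide | [Li+].[O-]c1cc(OCc2ccccc2)cc(OCc2ccccc2)c1[Si](C)(C)C | intermediate
10 | 3,5-bis(benzyloxy)-2-(trimethylsilyl)phenyl trifluoromethanesulfonate | C[Si](C)(C)c1c(OCc2ccccc2)cc(OCc2ccccc2)cc1OS(=O)(=O)C(F)(F)F | intermediate
11 | (R)-4-benzyl-1,3-oxazolidin-2-one | O=C1N[C@H](Cc2ccccc2)CO1 | starting material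
12 | succinyl chloride | O=C(Cl)CCC(=O)Cl | starting material
13 | 1,4-bis[(4R)-4-benzyl-2-oxo-1,3-oxazolidin-3-yl]butane-1,4-dione | O=C(CCC(=O)N1[C@H](Cc2ccccc2)COC1=O)N1[C@H](Cc2ccccc2)COC1=O | intermediate
14 | 4-methoxybenzaldehyde | COc1ccc(C=O)cc1 | starting material
15 | (2R,3R)-1,4-bis[(4R)-4-benzyl-2-oxo-1,3-oxazolidin-3-yl]-2,3-bis[(R)-hydroxy(4-methoxyphenyl)methyl]butane-1,4-dione | COc1ccc(cc1)[C@H](O)[C@H](C(=O)N1[C@H](Cc2ccccc2)COC1=O)[C@@H](C(=O)N1[C@H](Cc2ccccc2)COC1=O)[C@@H](O)c1ccc(OC)cc1 | intermediate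
16 | (3R,3aR,6R,6aR)-3,6-bis(4-methoxyphenyl)tetrahydro-1H,3H-furo[3,4-c]furan-1,4-dione (cis-fused, both aryl groups exo) | COc1ccc(cc1)[C@H](O2)[C@H](C3=O)[C@@H](C2=O)[C@@H](O3)c1ccc(OC)cc1 | intermediate
17 | (3R,4R,5R)-3-[(R)-hydroxy(4-methoxyphenyl)methyl]-5-(4-methoxyphenyl)-4-(morpholine-4-carbonyl)oxolan-2-one | COc1ccc(cc1)[C@H](O)[C@H](C3=O)[C@@H](C(=O)N2CCOCC2)[C@@H](O3)c1ccc(OC)cc1 | intermediate
18 | (3R,4R,5R)-3-[(R)-[(tert-butyldimethylsilyl)oxy](4-methoxyphenyl)methyl]-5-(4-methoxyphenyl)-4-(morpholine-4-carbonyl)oxolan-2-one | COc1ccc(cc1)[C@H](O[Si](C)(C)C(C)(C)C)[C@H](C3=O)[C@@H](C(=O)N2CCOCC2)[C@@H](O3)c1ccc(OC)cc1 | intermediate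
19 | (2R,3R)-2-[(R)-[(tert-butyldimethylsilyl)oxy](4-methoxyphenyl)methyl]-3-[(R)-hydroxy(4-methoxyphenyl)methyl]-1,4-di(morpholin-4-yl)butane-1,4-dione | COc1ccc(cc1)[C@H](O[Si](C)(C)C(C)(C)C)[C@H](C(=O)N2CCOCC2)[C@@H](C(=O)N2CCOCC2)[C@@H](O)c1ccc(OC)cc1 | intermediate
20 | 3,5-dimethoxybenzyne (1,2-didehydro-3,5-dimethoxybenzene) | COC1=CC(OC)=CC#C1 | intermediate
21 | mono-hemiaminal, held as its alkoxide: (2R,3R)-5,7-dimethoxy-2-(4-methoxyphenyl)-4-(morpholin-4-yl)chroman-4-ol carrying at C3 the (1R,2R)-2-[(tert-butyldimethylsilyl)oxy]-2-(4-methoxyphenyl)-1-(morpholine-4-carbonyl)ethyl arm; C4 not assigned | COc1ccc(cc1)[C@H](O[Si](C)(C)C(C)(C)C)[C@H](C(=O)N2CCOCC2)[C@@H](C(O)(N3CCOCC3)c3c(OC)cc(OC)cc3O4)[C@@H]4c1ccc(OC)cc1 | intermediate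
22 | 3,5-bis(benzyloxy)benzyne (1,2-didehydro-3,5-bis(benzyloxy)benzene) | C1(OCc2ccccc2)=CC(OCc2ccccc2)=CC#C1 | intermediate
23 | bis-hemiaminal, held as its dialkoxide: the (2R,3R,2''R,3''R)-3,3''-linked bis(chroman-4-ol) with a morpholin-4-yl group at C4 and C4'', 5,7-bis(benzyloxy) on one unit and 5'',7''-dimethoxy on the other; C4 and C4'' not assigned | COc1ccc(cc1)[C@H](Oc2cc(OCc3ccccc3)cc(OCc3ccccc3)c2C2(O)N3CCOCC3)[C@H]2[C@@H](C(O)(N3CCOCC3)c3c(OC)cc(OC)cc3O4)[C@@H]4c1ccc(OC)cc1 | intermediate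
24 | (2R,3R)-5,7-bis(benzyloxy)-3-[(2R,3R)-5,7-dimethoxy-2-(4-methoxyphenyl)-4-oxochroman-3-yl]-2-(4-methoxyphenyl)chroman-4-one | COc1ccc([C@@H]2Oc3cc(OCc4ccccc4)cc(OCc4ccccc4)c3C(=O)[C@@H]2[C@H]2C(=O)c3c(OC)cc(OC)cc3O[C@H]2c2ccc(OC)cc2)cc1 | intermediate
25 | (2R,3R)-5,7-dihydroxy-3-[(2R,3R)-5-hydroxy-7-methoxy-2-(4-methoxyphenyl)-4-oxochroman-3-yl]-2-(4-methoxyphenyl)chroman-4-one | COc1ccc([C@@H]2Oc3cc(O)cc(O)c3C(=O)[C@@H]2[C@H]2C(=O)c3c(O)cc(OC)cc3O[C@H]2c2ccc(OC)cc2)cc1 | target

Total step count: 12. Longest linear sequence: 8 steps (steps 5 to 12); steps 1–2 and 3–4 are two-step side branches that deliver the aryne precursors 5 and 10.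

Steps most likely to fail

Step 11 (key step). The aryl anion may be quenched by proton transfer from the amide α-C–H, followed by β-elimination of the new aryloxide, before it closes onto the amide carbonyl. The silyl ether may be lost during the first stage, so that the two arynes cross over. A hemiaminal may collapse before the quench and allow epimerisation at C3 or C3''. The fallback uses known reactions only, sets out from 16 and comes back at 24. At −78 °C in THF one lactone of 16 is opened by 2-fluoro-4,6-dimethoxyphenyllithium F1, made from the aryl bromide and n-BuLi. The lithium lactolate formed masks the first ketone and its charge should disfavour a second addition of the same reagent. The other lactone is then opened in the same flask by 2,4-bis(benzyloxy)-6-fluorophenyllithium F2, which after work-up should give (2R,3R)-1-[2,4-bis(benzyloxy)-6-fluorophenyl]-4-(2-fluoro-4,6-dimethoxyphenyl)-2,3-bis[(R)-hydroxy(4-methoxyphenyl)methyl]butane-1,4-dione F3. Cs2CO3 in DMF at 23 °C then closes both rings C by intramolecular nucleophilic aromatic substitution of each β-alkoxide on its ortho fluorine, which gives 24.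

Step 6. The second enolisation or the second aldol addition may stall at the mono-adduct, or the second addition may be mismatched with the stereocentres already set and give the unsymmetrical diastereomer. The fallback sets out from 14 and comes back at 16. The dianion of N,N,N',N'-tetramethylsuccinamide (lithium diisopropylamide, LiN(i-Pr)2, 2.2 equiv, THF, −78 °C) is added twice to 14 to give racemic (2R*,3R*)-2,3-bis[(R*)-hydroxy(4-methoxyphenyl)methyl]-N,N,N',N'-tetramethylbutanediamide F4. TsOH in toluene at 80 °C lactonises it with loss of dimethylamine, under thermodynamic control at the benzylic carbons, to the racemic exo,exo-bislactone F5. Preparative chromatography on a chiral stationary phase separates 16 from its enantiomer.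

Step 12. The Lewis acid may ionise a p-methoxybenzylic C2–O1 bond, with epimerisation at C2 or opening of ring C, or the chelate-directed demethylation may stop short. The fallback sets out from 24 and comes back at 25. Hydrogenolysis (H2, Pd/C, EtOAc/THF, 23 °C) removes both benzyl groups under neutral conditions to give (2R,3R)-3-[(2R,3R)-5,7-dimethoxy-2-(4-methoxyphenyl)-4-oxochroman-3-yl]-5,7-dihydroxy-2-(4-methoxyphenyl)chroman-4-one F6. MgI2·OEt2 in THF at 50 °C then cleaves only the chelated 5''-methyl ether to give 25.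

Further compounds
F1 | step 11 | 2-fluoro-4,6-dimethoxyphenyllithium | [Li]c1c(F)cc(OC)cc1OC
F2 | step 11 | 2,4-bis(benzyloxy)-6-fluorophenyllithium | [Li]c1c(F)cc(OCc2ccccc2)cc1OCc1ccccc1
F3 | step 11 | (2R,3R)-1-[2,4-bis(benzyloxy)-6-fluorophenyl]-4-(2-fluoro-4,6-dimethoxyphenyl)-2,3-bis[(R)-hydroxy(4-methoxyphenyl)methyl]butane-1,4-dione | COc1ccc(cc1)[C@H](O)[C@H](C(=O)c2c(F)cc(OCc3ccccc3)cc2OCc2ccccc2)[C@@H](C(=O)c2c(F)cc(OC)cc2OC)[C@@H](O)c1ccc(OC)cc1
F4 | step 6 | racemic (2R*,3R*)-2,3-bis[(R*)-hydroxy(4-methoxyphenyl)methyl]-N,N,N',N'-tetramethylbutanediamide (both enantiomers) | COc1ccc(cc1)[C@H](O)[C@H](C(=O)N(C)C)[C@@H](C(=O)N(C)C)[C@@H](O)c1ccc(OC)cc1.COc1ccc(cc1)[C@@H](O)[C@@H](C(=O)N(C)C)[C@H](C(=O)N(C)C)[C@H](O)c1ccc(OC)cc1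
F5 | step 6 | racemic exo,exo-3,6-bis(4-methoxyphenyl)tetrahydro-1H,3H-furo[3,4-c]furan-1,4-dione (16 and its enantiomer) | COc1ccc(cc1)[C@H](O2)[C@H](C3=O)[C@@H](C2=O)[C@@H](O3)c1ccc(OC)cc1.COc1ccc(cc1)[C@@H](O2)[C@@H](C3=O)[C@H](C2=O)[C@H](O3)c1ccc(OC)cc1
F6 | step 12 | (2R,3R)-3-[(2R,3R)-5,7-dimethoxy-2-(4-methoxyphenyl)-4-oxochroman-3-yl]-5,7-dihydroxy-2-(4-methoxyphenyl)chroman-4-one | COc1ccc([C@@H]2Oc3cc(O)cc(O)c3C(=O)[C@@H]2[C@H]2C(=O)c3c(OC)cc(OC)cc3O[C@H]2c2ccc(OC)cc2)cc1
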